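The partner charged to the flask equals 30.0 % of the two substrates together, and the look comes at 10 % conversion.

the same everywhere: left-handed substrate 0.20 M; right-handed substrate 0.20 M; free catalyst 15 mM; stray impurity 2.5 mM
- elm: partner 0.12 M; protic impurity 0.020 M; run made earlier
- flask: partner 0.120 M; protic impurity 0.0100 M

elm run (percent of the left-handed substrate and right-handed substrate together charged)

| time / min | left-handed product / % | left-handed substrate / % |
|---|---|---|
| 0.500 | 5.8 | 44.1 |
| 1.00 | 7.1 | 41.6 |
| 2.50 | 12.7 | 37.3 |
| 6.00 | 15.1 | 35.0 |

(each reading ± 1 percentage point)

- apparent order in free catalyst when 10 % of the left-handed substrate and right-handed substrate together are converted (percent change of the rate of making left-handed product for one percent more free catalyst charged)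
- apparent order in partner when 10 % of the left-handed substrate and right-handed substrate together are converted (percent change of the rate of making left-handed product for one percent more partner charged)

- free catalyst is single-handed; left-handed substrate and right-handed substrate are mirror images of each other, charged as a racemate, each of them at the stated concentration
- no earlier run changes the charge of free catalyst; that part of a forecast is a guess
- no earlier run changes the charge of protic impurity; that part of a forecast is a guess
- no earlier run changes the charge of partner; that part of a forecast is a guess

What stops the elm run? Not substrate: at 6.00 min the left-handed product reads 15.1 %, and left-handed substrate still reads 35.0 %.

Who is the suspect? Partner, the limiting reagent. I assume each protic impurity destroys one partner and each converted substrate uses one. In the elm run that leaves partner for 25.0 % of the substrates, more than the product reading. The rest can go to the right-handed substrate.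

Why should an order exceed one? Because the question holds conversion fixed. The loss is then a fixed amount, so one percent more charge raises the remainder by more than one percent. If the rate is first order in the remainder, the order in the charge is charge over remainder.

What is that for this flask? Charge less protic impurity less conversion leaves 58.3 % of the partner charge: the surviving fraction. Its inverse is 1.72.

And the free catalyst? If stray impurity removes its equal amount, 83.3 % of the catalyst charge survives, and the inverse is 1.20.

Where is this weak? No earlier run varied either charge, so both orders rest on assumption.

The forecast gives 1.2 for catalyst (0.85 to 1.45), equal to mine. For partner it gives 1.6 (0.9 to 2), lower than mine. Its ground for the lower figure is “Some saturation would lower this”.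

The flask gives 1.2 for catalyst and 1.7 for partner.

    partner + free catalyst + left-handed substrate → free catalyst + left-handed product (k = 210 M⁻² min⁻¹)
    partner + free catalyst + right-handed substrate → free catalyst + right-handed product (k = 130 M⁻² min⁻¹)
    free catalyst + stray impurity → spent catalyst (k = 40000 M⁻¹ min⁻¹)
    partner + protic impurity → quenched reagent (k = 220 M⁻¹ min⁻¹)

The flask reaches the conversion asked about at 0.560 min. The surviving fraction 58.3 % has inverse 1.72. The quench of partner by protic impurity is part of the reason, adding 0.215 to the order. Remove that step from the flask and the surviving fraction becomes 66.7 %, with inverse 1.50. The simulated run without the step gives an order of 1.5.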